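**Retrosynthetic overview**
- The target comes from its 5,7-bis-MOM ether. In that ether, ring C is cut in one move at O1–C8a and C4–C4a, which gives an (S)-4-aryl-β-lactone and a ring-A aryne (from an o-silylaryl triflate).
- Enabling feature: in ring C the chain O1–C2–C3–C4 is a β-oxy-acyl unit whose two ends sit on the adjacent ring-A carbons C8a and C4a. Joining O1 to C4 gives a four-membered oxetan-2-one, and C4a/C8a are the two carbons of an aryne, so ring C is that oxetanone expanded by two atoms.
- The C5 oxygen next to C4a steers the aryne regiochemistry. The only stereocentre, C2, lies inside the lactone and keeps all four of its bonds.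
- The lactone comes from 4'-hydroxyacetophenone by O-prenylation, Claisen condensation, asymmetric transfer hydrogenation (sets C2) and lactonisation. The aryne precursor comes from phloroglucinol by two carbamate-directed ortho-metalations (TMS at the future C4a, prenyl at C8).
- Ring order: rings A and B are bought as benzene rings. The oxetanone is closed in step 11 and expanded to ring C in step 12.

Key step: step 12

Assumption: flavanone numbering (O1, C2, C3, C4, C4a, C5–C8, C8a) is used throughout, "prenyl" means 3-methylbut-2-en-1-yl, and the SMILES corresponds to the (2S) enantiomer.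

**Step 1**
Reactants: 1 phloroglucinol (benzene-1,3,5-triol)
Product: 2 3,5-bis(methoxymethoxy)phenol
Conditions: MOMCl (2 equiv), i-Pr2NEt, CH2Cl2/DMF, 0 °C to rt; chromatography
Reagents that add atoms: chloromethyl methyl ether (MOMCl), COCCl
Why: Williamson-type O-alkylation of a triol with three equivalent hydroxyls is statistical but structurally unambiguous, and the mono- and tris-ethers can be separated and recycled.

**Step 2**
Reactants: 2 3,5-bis(methoxymethoxy)phenol
Product: 3 3,5-bis(methoxymethoxy)phenyl N,N-diethylcarbamate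
Conditions: Et2NCOCl, K2CO3, MeCN, reflux
Reagents that add atoms: N,N-diethylcarbamoyl chloride, CCN(CC)C(=O)Cl
Why: O-carbamoylation of the only free phenol places the strongest oxygen-based director for ortho-metalation on the oxygen that later becomes the leaving group at C8a.

**Step 3**
Reactants: 3 3,5-bis(methoxymethoxy)phenyl N,N-diethylcarbamate
Product: 5 3,5-bis(methoxymethoxy)-2-(trimethylsilyl)phenyl N,N-diethylcarbamate, via aryllithium 4 (not isolated)
Conditions: s-BuLi, TMEDA, THF, −78 °C; TMSCl, −78 °C to rt
Reagents that add atoms: chlorotrimethylsilane, C[Si](C)(C)Cl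
Why: Directed ortho-metalation: the carbamate outranks OMOM as director, so lithiation should occur at one of the two equivalent CH positions flanked by carbamate and OMOM rather than between the two OMOM groups, and the silyl quench at −78 °C forestalls the anionic ortho-Fries shift.

**Step 4**
Reactants: 5 3,5-bis(methoxymethoxy)-2-(trimethylsilyl)phenyl N,N-diethylcarbamate; 6 prenyl bromide (1-bromo-3-methylbut-2-ene)
Product: 8 3,5-bis(methoxymethoxy)-2-(3-methylbut-2-en-1-yl)-6-(trimethylsilyl)phenyl N,N-diethylcarbamate, via aryllithium 7 (not isolated)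
Conditions: s-BuLi, TMEDA, THF, −78 °C; 6, −78 to −20 °C
Reagents that add atoms: none
Why: A second directed ortho-metalation should again choose the carbamate-flanked CH, SN2 allylation at the primary end of prenyl bromide gives the linear prenyl group, and silicon was introduced first so that no benzylic-allylic CH2 competes for the base.

**Step 5**
Reactants: 8 3,5-bis(methoxymethoxy)-2-(3-methylbut-2-en-1-yl)-6-(trimethylsilyl)phenyl N,N-diethylcarbamate
Product: 9 3,5-bis(methoxymethoxy)-2-(3-methylbut-2-en-1-yl)-6-(trimethylsilyl)phenol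
Conditions: LiAlH4, THF, 0 °C to reflux; Na2SO4·10H2O
Reagents that add atoms: none
Why: Hydride reduction of the aryl carbamate (acyl substitution with aryloxide as leaving group) frees the hindered phenol without acid, which spares the protodesilylation-prone aryl–Si bond, the acetals and the alkene.

**Step 6**
Reactants: 9 3,5-bis(methoxymethoxy)-2-(3-methylbut-2-en-1-yl)-6-(trimethylsilyl)phenol
Product: 10 3,5-bis(methoxymethoxy)-2-(3-methylbut-2-en-1-yl)-6-(trimethylsilyl)phenyl trifluoromethanesulfonate
Conditions: Tf2O, pyridine, CH2Cl2, −78 to 0 °C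
Reagents that add atoms: trifluoromethanesulfonic anhydride, O=S(=O)(OS(=O)(=O)C(F)(F)F)C(F)(F)F
Why: O-sulfonylation of the phenol gives the o-(trimethylsilyl)aryl triflate, the standard fluoride-triggered aryne precursor.

**Step 7**
Reactants: 11 4'-hydroxyacetophenone; 6 prenyl bromide
Product: 12 4'-(3-methylbut-2-en-1-yloxy)acetophenone
Conditions: K2CO3, acetone, reflux
Reagents that add atoms: none
Why: Williamson ether synthesis on the only acidic OH installs the 4'-O-prenyl group before any competing phenol exists in the molecule.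

**Step 8**
Reactants: 12 4'-(3-methylbut-2-en-1-yloxy)acetophenone
Product: 13 ethyl 3-oxo-3-[4-(3-methylbut-2-en-1-yloxy)phenyl]propanoate
Conditions: NaH, (EtO)2CO, THF, reflux; AcOH quench
Reagents that add atoms: diethyl carbonate, CCOC(=O)OCC
Why: Crossed Claisen condensation of the methyl ketone enolate with a non-enolisable carbonate is driven to completion by deprotonation of the β-keto ester.

**Step 9**
Reactants: 13 ethyl 3-oxo-3-[4-(3-methylbut-2-en-1-yloxy)phenyl]propanoate
Product: 14 ethyl (S)-3-hydroxy-3-[4-(3-methylbut-2-en-1-yloxy)phenyl]propanoate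
Conditions: RuCl[(S,S)-TsDPEN](p-cymene) (cat.), HCO2H–Et3N azeotrope, 30 °C
Reagents that add atoms: none
Why: Noyori–Ikariya asymmetric transfer hydrogenation: the (S,S)-TsDPEN ruthenium hydride reduces aryl ketones through an outer-sphere six-membered transition state ordered by an aryl CH/π contact, which should give the (S)-carbinol and so sets the future C2, while isolated alkenes are not touched.

**Step 10**
Reactants: 14 ethyl (S)-3-hydroxy-3-[4-(3-methylbut-2-en-1-yloxy)phenyl]propanoate
Product: 15 (S)-3-hydroxy-3-[4-(3-methylbut-2-en-1-yloxy)phenyl]propanoic acid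
Conditions: LiOH, THF/H2O, 0 °C to rt; cold dilute HCl to pH 4
Reagents that add atoms: lithium hydroxide, [Li+].[OH-]
Why: Ester saponification at low temperature with acidification only to pH 4 leaves the acid-sensitive p-alkoxybenzylic carbinol and its configuration untouched.

**Step 11**
Reactants: 15 (S)-3-hydroxy-3-[4-(3-methylbut-2-en-1-yloxy)phenyl]propanoic acid
Product: 17 (S)-4-[4-(3-methylbut-2-en-1-yloxy)phenyl]oxetan-2-one, via mixed carboxylic sulfonic anhydride 16 (not isolated)
Conditions: PhSO2Cl, pyridine, 0 °C; cold neutral work-up, used at once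
Reagents that add atoms: none
Why: β-Lactonisation by carboxyl activation: the carboxylate is sulfonylated faster than the alcohol and the hydroxyl closes 4-exo-trig on the mixed anhydride, so the C–O bond at the stereocentre is never broken and the (S) configuration is retained.

**Step 12**
Reactants: 10 3,5-bis(methoxymethoxy)-2-(3-methylbut-2-en-1-yl)-6-(trimethylsilyl)phenyl trifluoromethanesulfonate; 17 (S)-4-[4-(3-methylbut-2-en-1-yloxy)phenyl]oxetan-2-one
Product: 21 (2S)-5,7-bis(methoxymethoxy)-8-(3-methylbut-2-en-1-yl)-2-[4-(3-methylbut-2-en-1-yloxy)phenyl]chroman-4-one, via aryne 18 (not isolated), via potassium alkoxide acyl fluoride 19 (not isolated), via aryl anion 20 (not isolated)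
Conditions: KF, 18-crown-6, THF, 0 °C to rt, slow addition of 10; pH 7 buffer quench
Reagents that add atoms: none
Why: Proposed new method: fluoride plays two roles, it desilylates 10 to release aryne 18 and it opens the strained acyl–oxygen bond of 17 reversibly (the hard-nucleophile mode of β-lactones) to the β-alkoxide acyl fluoride 19, whose oxygen adds to the aryne to give aryl anion 20, which closes on the acyl fluoride and returns fluoride, so that C8a and C4a are inserted into the O1–C4 bond and the four-membered oxetanone becomes the six-membered pyranone. The closest known reaction types are the insertion of arynes into the N–C(O) bond of NH β-lactams (to 2,3-dihydroquinolin-4-ones), the aryne–salicylate annulation to xanthones (O-arylation followed by acyl capture of the aryl anion) and the two-carbon ring expansion of cyclic β-keto esters by aryne acyl-alkylation, whereas the C(acyl)–O bond of a lactone has not been used in this way. The single ring closure is the 6-exo-trig attack of the C4a carbanion on the acyl fluoride carbon C4. No stereocentre is created, since C2 comes from 17 and none of its four bonds is broken at any stage, so the (S) configuration should be carried over unchanged. The regiochemistry (O1 to C8a, C4 to C4a) rests on the OMOM group at C5 next to the triple bond, which polarises and distorts 3-alkoxyarynes so that nucleophiles attack the distal carbon and the carbanion develops beside the oxygen. The step needs alkoxide capture to outrun the aryne–ene reaction of the prenyl groups, lactone oligomerisation, protonation of 20 and base-induced retro-oxa-Michael opening of 21, which is addressed by an aprotic solvent of low acidity, slow addition of 10, low temperature and an immediate buffered quench.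

**Step 13**
Reactants: 21 (2S)-5,7-bis(methoxymethoxy)-8-(3-methylbut-2-en-1-yl)-2-[4-(3-methylbut-2-en-1-yloxy)phenyl]chroman-4-one
Product: 22 (2S)-5,7-dihydroxy-8-(3-methylbut-2-en-1-yl)-2-[4-(3-methylbut-2-en-1-yloxy)phenyl]chroman-4-one (CNP0558191.1)
Conditions: HCl (cat.), MeOH, 0 °C to rt
Reagents that add atoms: none
Why: Acid-catalysed transacetalisation of the two aryl MOM acetals with methanol proceeds through an oxocarbenium ion far more readily than protonation of the trisubstituted alkenes or of the allylic aryl ether, and flavanones are configurationally stable on the acidic side, so C2 should not be scrambled.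

**Compound list**
1 | phloroglucinol | Oc1cc(O)cc(O)c1 | starting material
2 | 3,5-bis(methoxymethoxy)phenol | COCOc1cc(O)cc(OCOC)c1 | intermediate
3 | 3,5-bis(methoxymethoxy)phenyl N,N-diethylcarbamate | CCN(CC)C(=O)Oc1cc(OCOC)cc(OCOC)c1 | intermediate
4 | 2-lithio-3,5-bis(methoxymethoxy)phenyl N,N-diethylcarbamate (not isolated) | CCN(CC)C(=O)Oc1cc(OCOC)cc(OCOC)c1[Li] | intermediate
5 | 3,5-bis(methoxymethoxy)-2-(trimethylsilyl)phenyl N,N-diethylcarbamate | CCN(CC)C(=O)Oc1cc(OCOC)cc(OCOC)c1[Si](C)(C)C | intermediate
6 | prenyl bromide (1-bromo-3-methylbut-2-ene) | CC(C)=CCBr | starting material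
7 | 2-lithio-3,5-bis(methoxymethoxy)-6-(trimethylsilyl)phenyl N,N-diethylcarbamate (not isolated) | CCN(CC)C(=O)Oc1c([Li])c(OCOC)cc(OCOC)c1[Si](C)(C)C | intermediate
8 | 3,5-bis(methoxymethoxy)-2-(3-methylbut-2-en-1-yl)-6-(trimethylsilyl)phenyl N,N-diethylcarbamate | CCN(CC)C(=O)Oc1c(CC=C(C)C)c(OCOC)cc(OCOC)c1[Si](C)(C)C | intermediate
9 | 3,5-bis(methoxymethoxy)-2-(3-methylbut-2-en-1-yl)-6-(trimethylsilyl)phenol | Oc1c(CC=C(C)C)c(OCOC)cc(OCOC)c1[Si](C)(C)C | intermediate
10 | 3,5-bis(methoxymethoxy)-2-(3-methylbut-2-en-1-yl)-6-(trimethylsilyl)phenyl trifluoromethanesulfonate | O=S(=O)(Oc1c(CC=C(C)C)c(OCOC)cc(OCOC)c1[Si](C)(C)C)C(F)(F)F | intermediate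
11 | 4'-hydroxyacetophenone | CC(=O)c1ccc(O)cc1 | starting material
12 | 4'-(3-methylbut-2-en-1-yloxy)acetophenone | CC(=O)c1ccc(OCC=C(C)C)cc1 | intermediate
13 | ethyl 3-oxo-3-[4-(3-methylbut-2-en-1-yloxy)phenyl]propanoate | CCOC(=O)CC(=O)c1ccc(OCC=C(C)C)cc1 | intermediate
14 | ethyl (S)-3-hydroxy-3-[4-(3-methylbut-2-en-1-yloxy)phenyl]propanoate | CCOC(=O)C[C@H](O)c1ccc(OCC=C(C)C)cc1 | intermediate
15 | (S)-3-hydroxy-3-[4-(3-methylbut-2-en-1-yloxy)phenyl]propanoic acid | OC(=O)C[C@H](O)c1ccc(OCC=C(C)C)cc1 | intermediate
16 | benzenesulfonic (S)-3-hydroxy-3-[4-(3-methylbut-2-en-1-yloxy)phenyl]propanoic anhydride (not isolated) | O=C(C[C@H](O)c1ccc(OCC=C(C)C)cc1)OS(=O)(=O)c1ccccc1 | intermediate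
17 | (S)-4-[4-(3-methylbut-2-en-1-yloxy)phenyl]oxetan-2-one | O=C1C[C@@H](c2ccc(OCC=C(C)C)cc2)O1 | intermediate
18 | 3,5-bis(methoxymethoxy)-6-(3-methylbut-2-en-1-yl)benzyne (not isolated) | COCOC1=CC(OCOC)=C(CC=C(C)C)C#C1 | intermediate
19 | potassium (S)-3-fluoro-3-oxo-1-[4-(3-methylbut-2-en-1-yloxy)phenyl]propan-1-olate (not isolated) | O=C(F)C[C@H]([O-])c1ccc(OCC=C(C)C)cc1.[K+] | intermediate
20 | potassium aryl anion: (S)-3-aryloxy-3-[4-(3-methylbut-2-en-1-yloxy)phenyl]propanoyl fluoride, carbanion at the ring carbon between the ether oxygen and OMOM (not isolated) | O=C(F)C[C@H](Oc1c(CC=C(C)C)c(OCOC)cc(OCOC)[c-]1)c1ccc(OCC=C(C)C)cc1.[K+] | intermediate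
21 | (2S)-5,7-bis(methoxymethoxy)-8-(3-methylbut-2-en-1-yl)-2-[4-(3-methylbut-2-en-1-yloxy)phenyl]chroman-4-one | CC(C)=CCOc1ccc([C@@H]2CC(=O)c3c(OCOC)cc(OCOC)c(CC=C(C)C)c3O2)cc1 | intermediate
22 | (2S)-5,7-dihydroxy-8-(3-methylbut-2-en-1-yl)-2-[4-(3-methylbut-2-en-1-yloxy)phenyl]chroman-4-one | CC(C)=CCOc1ccc([C@@H]2CC(=O)c3c(O)cc(O)c(CC=C(C)C)c3O2)cc1 | target

**Step count**
Total steps: 13. Longest linear sequence: 8 steps (1–6, 12, 13). The second branch (7–11) joins at step 12.

**Steps most likely to fail**

Step 12 (new method).
- What may go wrong: the ring-opened alkoxide may be consumed by oligomerisation of the lactone, or it may lose the race for the aryne to the ene reaction with the prenyl groups. The aryl anion may be protonated before acyl capture. Prolonged contact with fluoride may open the product by retro-oxa-Michael reaction and erode the enantiomeric purity.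
- Fallback (known chemistry, from 14 and 10, returning at 21): hydroxy ester 14 is dehydrated and saponified (KOH, EtOH, reflux) to (E)-4-(prenyloxy)cinnamic acid F1.
- F1 and 10 with CsF in hot THF undergo the known insertion of an aryne into the C–O bond of a carboxylic acid and give the 2'-hydroxychalcone F2.
- F2 closes by oxa-Michael addition under the same conditions (or NaOAc, EtOH, reflux) to the racemic flavanone F3.
- Kinetic resolution of F3 by Noyori–Ikariya transfer hydrogenation with the (R,R)-TsDPEN ruthenium catalyst should reduce the (R)-ketone to the cis-flavan-4-ol F4 and leave the (S)-ketone 21.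

Step 11.
- What may go wrong: sulfonylation of the p-alkoxybenzylic hydroxyl instead of the carboxylate, followed by ionisation, would lead to elimination, racemisation or decarboxylative fragmentation. Intermolecular esterification also competes with the strained four-ring closure.
- Fallback (from 6, returning at 17): the ring is built by cycloaddition instead of cyclodehydration. Purchased 4-hydroxybenzaldehyde F5 is O-alkylated with 6 (K2CO3, acetone) to 4-(prenyloxy)benzaldehyde F6.
- Ketene F7 is generated from acetyl chloride and i-Pr2NEt. It is added to F6 in a catalytic asymmetric ketene–aldehyde [2+2] cyclocondensation (O-silylated cinchona alkaloid of the pseudoenantiomeric series that gives the (S)-lactone, lithium perchlorate co-catalyst, CH2Cl2/Et2O, −78 °C).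
- This gives 17 as a cold solution for direct use.

Step 13.
- What may go wrong: the acid may also ionise the aryl prenyl ether, or it may add the liberated 7-hydroxyl across the C8 prenyl alkene.
- Fallback (from 21, returning at 22): the Brønsted-acid solvolysis is replaced by a two-stage acetal-to-silyl-ether exchange. TMSOTf and 2,2'-bipyridyl in MeCN at 0 °C transfer the methoxymethyl groups to the pyridine nitrogen and give the 5,7-bis(trimethylsilyl) ether F8.
- F8 is hydrolysed by water at neutral pH to 22.

**Further compounds**
F1 | step 12 | (E)-3-[4-(3-methylbut-2-en-1-yloxy)phenyl]prop-2-enoic acid | OC(=O)/C=C/c1ccc(OCC=C(C)C)cc1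
F2 | step 12 | (E)-1-[2-hydroxy-4,6-bis(methoxymethoxy)-3-(3-methylbut-2-en-1-yl)phenyl]-3-[4-(3-methylbut-2-en-1-yloxy)phenyl]prop-2-en-1-one | COCOc1cc(OCOC)c(C(=O)/C=C/c2ccc(OCC=C(C)C)cc2)c(O)c1CC=C(C)C
F3 | step 12 | racemic 5,7-bis(methoxymethoxy)-8-(3-methylbut-2-en-1-yl)-2-[4-(3-methylbut-2-en-1-yloxy)phenyl]chroman-4-one | CC(C)=CCOc1ccc(C2CC(=O)c3c(OCOC)cc(OCOC)c(CC=C(C)C)c3O2)cc1
F4 | step 12 | (2R,4R)-5,7-bis(methoxymethoxy)-8-(3-methylbut-2-en-1-yl)-2-[4-(3-methylbut-2-en-1-yloxy)phenyl]chroman-4-ol | CC(C)=CCOc1ccc([C@H]2C[C@@H](O)c3c(OCOC)cc(OCOC)c(CC=C(C)C)c3O2)cc1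
F5 | step 11 | 4-hydroxybenzaldehyde (purchased) | O=Cc1ccc(O)cc1
F6 | step 11 | 4-(3-methylbut-2-en-1-yloxy)benzaldehyde | O=Cc1ccc(OCC=C(C)C)cc1
F7 | step 11 | ketene | C=C=O
F8 | step 13 | (2S)-8-(3-methylbut-2-en-1-yl)-2-[4-(3-methylbut-2-en-1-yloxy)phenyl]-5,7-bis(trimethylsilyloxy)chroman-4-one | CC(C)=CCOc1ccc([C@@H]2CC(=O)c3c(O[Si](C)(C)C)cc(O[Si](C)(C)C)c(CC=C(C)C)c3O2)cc1
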